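**Retrosynthetic overview**
1. 14 ⇐ 13 by removing the two MOM ethers on ring A last. 13 ⇐ 10 by opening pyran ring D at the bond between aryl carbon C2' of ring B and the ether oxygen. Compound 10 is a genistein-type isoflavone in which C2' still carries hydrogen and C3' carries a (Z)-3-hydroxy-3-methylbut-1-enyl chain.
2. Enabling feature: the 4'-OH of ring B is para to C1', and C1' is conjugated through C3=C2 with ring oxygen O1 of ring C, so two-electron oxidation dearomatises ring B at C1'. In the resulting cyclohexadienone, C2' (meta to O4', ortho to C1') is the β-carbon of the C4'=O enone. It is the only electrophilic ring carbon the tertiary hydroxyl of the C3' chain can reach, and O4' is locked as a carbonyl oxygen.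
3. 10 ⇐ Suzuki–Miyaura union (C3–C1') of 3-iodochromone 6 (rings A and C) with boronate 9 (ring B).
4. 6 ⇐ phloroacetophenone 1 + prenyl bromide 2 (C-prenylation, bis-MOM, enaminone, iodocyclisation). 9 ⇐ 6-bromocoumarin 7, whose lactone is a temporary ring that fixes the Z alkene and is opened by MeMgBr.
5. Ring order: rings A and B are bought as arenes, ring C closes in step 4, ring D closes in step 8.

Key step: step 8

Remark on the chemistry: isoflavone numbering is used (ring A C5–C8, ring C O1–C4, ring B C1'–C6', ring D = the dimethylpyran). The target has no stereocentre. The stereocentres of the transient compounds 11 and 12 are erased within the same step, so these two are drawn without configuration.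

Step 1
Reactants: 1 2,4,6-trihydroxyacetophenone; 2 prenyl bromide (1-bromo-3-methylbut-2-ene)
Product: 3 1-[2,4,6-trihydroxy-3-(3-methylbut-2-en-1-yl)phenyl]ethan-1-one
Conditions: KOH (1.0 equiv), H2O, 0 °C to rt
Reagents that add atoms: none
Why: C-alkylation of an ambident phloroglucinol phenolate, which a protic medium steers to carbon; C3 and C5 are equivalent, so only one mono-C-prenyl product is possible.

Step 2
Reactants: 3 1-[2,4,6-trihydroxy-3-(3-methylbut-2-en-1-yl)phenyl]ethan-1-one
Product: 4 1-[2-hydroxy-4,6-bis(methoxymethoxy)-3-(3-methylbut-2-en-1-yl)phenyl]ethan-1-one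
Conditions: MOMCl (2.1 equiv), iPr2NEt, CH2Cl2, 0 °C
Reagents that add atoms: chloromethyl methyl ether, COCCl
Why: O-alkylation (MOM acetal formation) should take the 4-OH and the less hindered 6-OH, while the 2-OH, flanked by prenyl and acetyl, stays chelated to the ketone and is kept free for the later closure that places prenyl at C8.

Step 3
Reactants: 4 1-[2-hydroxy-4,6-bis(methoxymethoxy)-3-(3-methylbut-2-en-1-yl)phenyl]ethan-1-one
Product: 5 (E)-3-(dimethylamino)-1-[2-hydroxy-4,6-bis(methoxymethoxy)-3-(3-methylbut-2-en-1-yl)phenyl]prop-2-en-1-one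
Conditions: Me2NCH(OMe)2 (2 equiv), toluene, 90 °C
Reagents that add atoms: N,N-dimethylformamide dimethyl acetal, COC(OC)N(C)C
Why: Condensation of a methyl ketone with an amide acetal gives the E-enaminone, the standard C1 homologation of 2-hydroxyacetophenones, and the chelated phenol is not methylated.

Step 4
Reactants: 5 (E)-3-(dimethylamino)-1-[2-hydroxy-4,6-bis(methoxymethoxy)-3-(3-methylbut-2-en-1-yl)phenyl]prop-2-en-1-one
Product: 6 3-iodo-5,7-bis(methoxymethoxy)-8-(3-methylbut-2-en-1-yl)-4H-chromen-4-one
Conditions: I2 (1.0 equiv, slow addition), CHCl3, 0 °C to rt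
Reagents that add atoms: iodine, II
Why: Iodocyclisation of a 2-hydroxyaryl enaminone, in which α-iodination gives an iminium ion, the phenol adds and dimethylamine leaves to close ring C; the enaminone is by far the most nucleophilic π system, so one equivalent of iodine should spare the prenyl alkene.

Step 5
Reactants: 7 6-bromocoumarin (6-bromo-2H-chromen-2-one)
Product: 8 4-bromo-2-[(Z)-3-hydroxy-3-methylbut-1-en-1-yl]phenol
Conditions: MeMgBr (3 equiv), THF, 0 °C to rt; sat. aq NH4Cl; purification on Et3N-deactivated silica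
Reagents that add atoms: methylmagnesium bromide, C[Mg]Br
Why: Double 1,2-Grignard addition to the lactone opens the temporary ring, and the Z geometry is inherited from the cyclic alkene of the coumarin; a neutral work-up avoids acid-induced loss of water.

Step 6
Reactants: 8 4-bromo-2-[(Z)-3-hydroxy-3-methylbut-1-en-1-yl]phenol
Product: 9 2-[(Z)-3-hydroxy-3-methylbut-1-en-1-yl]-4-(4,4,5,5-tetramethyl-1,3,2-dioxaborolan-2-yl)phenol
Conditions: B2pin2 (1.2 equiv), PdCl2(dppf) (3 mol %), KOAc (3 equiv), 1,4-dioxane, 80 °C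
Reagents that add atoms: bis(pinacolato)diboron, CC1(C)OB(OC1(C)C)B1OC(C)(C)C(C)(C)O1
Why: Miyaura borylation of an aryl bromide, a reaction that tolerates free phenols and alcohols, run in an acetate-buffered, acid-free medium that should leave the Z-allylic alcohol intact.

Step 7
Reactants: 6 3-iodo-5,7-bis(methoxymethoxy)-8-(3-methylbut-2-en-1-yl)-4H-chromen-4-one; 9 2-[(Z)-3-hydroxy-3-methylbut-1-en-1-yl]-4-(4,4,5,5-tetramethyl-1,3,2-dioxaborolan-2-yl)phenol
Product: 10 3-{4-hydroxy-3-[(Z)-3-hydroxy-3-methylbut-1-en-1-yl]phenyl}-5,7-bis(methoxymethoxy)-8-(3-methylbut-2-en-1-yl)-4H-chromen-4-one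
Conditions: Pd(PPh3)4 (5 mol %), K2CO3 (2 equiv), DME/H2O (4:1), 70 °C
Reagents that add atoms: none
Why: Suzuki–Miyaura coupling of a 3-iodochromone with a 4-hydroxyphenylboron reagent is the standard isoflavone synthesis, and the mildly basic medium is harmless to MOM ethers, both alkenes and the acid-labile chain.

Step 8
Reactants: 10 3-{4-hydroxy-3-[(Z)-3-hydroxy-3-methylbut-1-en-1-yl]phenyl}-5,7-bis(methoxymethoxy)-8-(3-methylbut-2-en-1-yl)-4H-chromen-4-one
Product: 13 3-(5-hydroxy-2,2-dimethyl-2H-chromen-8-yl)-5,7-bis(methoxymethoxy)-8-(3-methylbut-2-en-1-yl)-4H-chromen-4-one, via methoxy dienone 11 (not isolated), via oxa-Michael adduct 12 (not isolated)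
Conditions: PhI(OAc)2 (1.0 equiv), MeOH/CH2Cl2 (1:4), 0 °C; once 10 is consumed, camphorsulfonic acid (10 mol %), same flask, 0 °C to rt
Reagents that add atoms: methanol, CO (its methoxy group is carried only by 11 and 12 and leaves again; no reagent atom stays in 13)
Why: Proposed new method: PhI(OAc)2 binds the only free phenol (4'-OH) and takes two electrons out of ring B, the cation being stabilised at C1' through C3=C2 by the lone pair of ring-C oxygen O1, and methanol traps it at C1' to give the cross-conjugated dienone 11, just as 4-arylphenols and 4'-hydroxyflavones are known to give p-quinol ethers with trivalent iodine reagents. In 11 the polarity of ring B is reversed, C2' now being the β-carbon of the C4'=O enone, and under acid catalysis the tertiary hydroxyl of the Z chain on C3' should add to it (6-endo-trig oxa-Michael closure of ring D, geometrically akin to the chalcone-to-flavanone closure) to give 12. Ionisation of the C1'–OMe bond of 12 (again assisted by O1), loss of the C2' proton and enolisation expel methanol and restore the arene, which makes the sequence irreversible; the closest known reaction types are intramolecular oxa-Michael additions to cyclohexadienones and the conjugate addition/elimination of p-quinol ethers and quinone monoketals that delivers meta-functionalised phenols. Site selectivity: of the two β-carbons C2' and C6', only C2' lies within reach of the tether, and the isomeric pyran on O4' cannot form because O4' is a carbonyl oxygen at this oxidation level. Chemoselectivity: ring A carries no free phenol, its MOM ethers and the prenyl alkene react far more slowly with PhI(OAc)2 than a phenol does, and the acid is added only after the oxidant is spent, so the electron-rich product never meets it. The stereocentres of 11 and 12 are transient and disappear on rearomatisation, so no stereocontrol is needed.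

Step 9
Reactants: 13 3-(5-hydroxy-2,2-dimethyl-2H-chromen-8-yl)-5,7-bis(methoxymethoxy)-8-(3-methylbut-2-en-1-yl)-4H-chromen-4-one
Product: 14 5,7-dihydroxy-3-(5-hydroxy-2,2-dimethyl-2H-chromen-8-yl)-8-(3-methylbut-2-en-1-yl)-4H-chromen-4-one (target)
Conditions: 3 M aq HCl, MeOH, 45 °C
Reagents that add atoms: none
Why: Acid hydrolysis of aryl MOM acetals under mild conditions is the usual end game for prenylated flavonoids and should leave the prenyl alkene and the chromene untouched.

**Compound list**
1 | 2,4,6-trihydroxyacetophenone | CC(=O)c1c(O)cc(O)cc1O | starting material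
2 | prenyl bromide (1-bromo-3-methylbut-2-ene) | CC(C)=CCBr | starting material
3 | 1-[2,4,6-trihydroxy-3-(3-methylbut-2-en-1-yl)phenyl]ethan-1-one | CC(=O)c1c(O)cc(O)c(CC=C(C)C)c1O | intermediate
4 | 1-[2-hydroxy-4,6-bis(methoxymethoxy)-3-(3-methylbut-2-en-1-yl)phenyl]ethan-1-one | CC(=O)c1c(OCOC)cc(OCOC)c(CC=C(C)C)c1O | intermediate
5 | (E)-3-(dimethylamino)-1-[2-hydroxy-4,6-bis(methoxymethoxy)-3-(3-methylbut-2-en-1-yl)phenyl]prop-2-en-1-one | CN(C)/C=C/C(=O)c1c(OCOC)cc(OCOC)c(CC=C(C)C)c1O | intermediate
6 | 3-iodo-5,7-bis(methoxymethoxy)-8-(3-methylbut-2-en-1-yl)-4H-chromen-4-one | CC(C)=CCc1c(OCOC)cc(OCOC)c2c(=O)c(I)coc12 | intermediate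
7 | 6-bromocoumarin | O=c1ccc2cc(Br)ccc2o1 | starting material
8 | 4-bromo-2-[(Z)-3-hydroxy-3-methylbut-1-en-1-yl]phenol | CC(C)(O)/C=C\c1cc(Br)ccc1O | intermediate
9 | 2-[(Z)-3-hydroxy-3-methylbut-1-en-1-yl]-4-(4,4,5,5-tetramethyl-1,3,2-dioxaborolan-2-yl)phenol | CC(C)(O)/C=C\c1cc(B2OC(C)(C)C(C)(C)O2)ccc1O | intermediate
10 | 3-{4-hydroxy-3-[(Z)-3-hydroxy-3-methylbut-1-en-1-yl]phenyl}-5,7-bis(methoxymethoxy)-8-(3-methylbut-2-en-1-yl)-4H-chromen-4-one | CC(C)=CCc1c(OCOC)cc(OCOC)c2c(=O)c(-c3ccc(O)c(/C=C\C(C)(C)O)c3)coc12 | intermediate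
11 | 3-{3-[(Z)-3-hydroxy-3-methylbut-1-en-1-yl]-1-methoxy-4-oxocyclohexa-2,5-dien-1-yl}-5,7-bis(methoxymethoxy)-8-(3-methylbut-2-en-1-yl)-4H-chromen-4-one (racemic, not isolated) | CC(C)=CCc1c(OCOC)cc(OCOC)c2c(=O)c(C3(OC)C=CC(=O)C(/C=C\C(C)(C)O)=C3)coc12 | intermediate
12 | 3-(8-methoxy-2,2-dimethyl-5-oxo-4a,5,8,8a-tetrahydro-2H-chromen-8-yl)-5,7-bis(methoxymethoxy)-8-(3-methylbut-2-en-1-yl)-4H-chromen-4-one (diastereomer mixture, not isolated) | CC(C)=CCc1c(OCOC)cc(OCOC)c2c(=O)c(C3(OC)C=CC(=O)C4C=CC(C)(C)OC43)coc12 | intermediate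
13 | 3-(5-hydroxy-2,2-dimethyl-2H-chromen-8-yl)-5,7-bis(methoxymethoxy)-8-(3-methylbut-2-en-1-yl)-4H-chromen-4-one | CC(C)=CCc1c(OCOC)cc(OCOC)c2c(=O)c(-c3ccc(O)c4c3OC(C)(C)C=C4)coc12 | intermediate
14 | 5,7-dihydroxy-3-(5-hydroxy-2,2-dimethyl-2H-chromen-8-yl)-8-(3-methylbut-2-en-1-yl)-4H-chromen-4-one | CC(C)=CCc1c(O)cc(O)c2c(=O)c(-c3ccc(O)c4c3OC(C)(C)C=C4)coc12 | target

**Step count**
Total steps: 9. Longest linear sequence: 7 (steps 1, 2, 3, 4, 7, 8, 9).

**Steps most likely to fail**

Step 8 (Proposed new method). Several processes may outrun the addition of the hydroxyl to C2'. The protonated dienone may undergo 1,2-migration of the chromonyl group (dienone–phenol pathway) or add methanol at C6'. It may also lose the tertiary allylic hydroxyl by ionisation. The oxidation itself may be diverted onto the styrene-type chain.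

The fallback uses known chemistry, sets out from 6 and comes back at 14. Ring D is built on the ring B fragment before the union by the aryl propargyl ether route.
- Commercial 4-bromoresorcinol is mono-protected (MOMCl, iPr2NEt, CH2Cl2, 0 °C) at the less hindered hydroxyl para to bromine to give 2-bromo-5-(methoxymethoxy)phenol F1.
- O-alkylation with 3-chloro-3-methylbut-1-yne (K2CO3, KI, CuI cat., acetone, reflux) gives 1-bromo-4-(methoxymethoxy)-2-[(2-methylbut-3-yn-2-yl)oxy]benzene F2.
- Heating in N,N-diethylaniline triggers propargyl Claisen rearrangement, 1,5-hydrogen shift and oxa-6π closure. The closure can only go onto the one free ortho carbon and should give 8-bromo-5-(methoxymethoxy)-2,2-dimethyl-2H-chromene F3.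
- Borylation under the conditions of step 6 gives 2-[5-(methoxymethoxy)-2,2-dimethyl-2H-chromen-8-yl]-4,4,5,5-tetramethyl-1,3,2-dioxaborolane F4.
- Coupling with 6 under the conditions of step 7 gives 5,7-bis(methoxymethoxy)-3-[5-(methoxymethoxy)-2,2-dimethyl-2H-chromen-8-yl]-8-(3-methylbut-2-en-1-yl)-4H-chromen-4-one F5.
- The conditions of step 9 convert F5 into 14.

Step 4. Iodonium attack on the electron-rich trisubstituted alkene, assisted by the neighbouring free phenol (iodoetherification), may compete with iodination of the enaminone.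

The fallback sets out from 1 and comes back at 6. A much less nucleophilic allyl group is carried through the iodine step and turned into prenyl afterwards.
- 1 is C-allylated (allyl bromide, KOH, H2O) to 3-allyl-2,4,6-trihydroxyacetophenone F6.
- F6 is protected as in step 2 to 1-[3-allyl-2-hydroxy-4,6-bis(methoxymethoxy)phenyl]ethan-1-one F7.
- F7 is condensed as in step 3 to (E)-1-[3-allyl-2-hydroxy-4,6-bis(methoxymethoxy)phenyl]-3-(dimethylamino)prop-2-en-1-one F8.
- F8 is cyclised as in step 4 to 8-allyl-3-iodo-5,7-bis(methoxymethoxy)-4H-chromen-4-one F9.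
- Cross metathesis of F9 with excess 2-methylbut-2-ene (second-generation Grubbs catalyst, CH2Cl2, 40 °C) should give 6.

Step 6. Thermal or palladium-assisted loss of water from the Z-allylic alcohol, with closure onto the free phenol oxygen, may occur at 80 °C, as may protodeboronation of the electron-rich boronate.

The fallback sets out from 8 and comes back at 10. Palladium-catalysed borylation is replaced by cryogenic halogen–metal exchange on the dianion.
- 8 is deprotonated twice (NaH, THF, 0 °C).
- It is then treated with t-BuLi (2.1 equiv, −78 °C) and B(OiPr)3.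
- Neutral aqueous NH4Cl work-up gives {4-hydroxy-3-[(Z)-3-hydroxy-3-methylbut-1-en-1-yl]phenyl}boronic acid F10.
- F10 is used in place of 9 under the conditions of step 7 to give 10.

**Further compounds**
F1 | step 8 | 2-bromo-5-(methoxymethoxy)phenol | COCOc1ccc(Br)c(O)c1
F2 | step 8 | 1-bromo-4-(methoxymethoxy)-2-[(2-methylbut-3-yn-2-yl)oxy]benzene | COCOc1ccc(Br)c(OC(C)(C)C#C)c1
F3 | step 8 | 8-bromo-5-(methoxymethoxy)-2,2-dimethyl-2H-chromene | COCOc1ccc(Br)c2c1C=CC(C)(C)O2
F4 | step 8 | 2-[5-(methoxymethoxy)-2,2-dimethyl-2H-chromen-8-yl]-4,4,5,5-tetramethyl-1,3,2-dioxaborolane | COCOc1ccc(B3OC(C)(C)C(C)(C)O3)c2c1C=CC(C)(C)O2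
F5 | step 8 | 5,7-bis(methoxymethoxy)-3-[5-(methoxymethoxy)-2,2-dimethyl-2H-chromen-8-yl]-8-(3-methylbut-2-en-1-yl)-4H-chromen-4-one | CC(C)=CCc1c(OCOC)cc(OCOC)c2c(=O)c(-c3ccc(OCOC)c4c3OC(C)(C)C=C4)coc12
F6 | step 4 | 3-allyl-2,4,6-trihydroxyacetophenone | CC(=O)c1c(O)cc(O)c(CC=C)c1O
F7 | step 4 | 1-[3-allyl-2-hydroxy-4,6-bis(methoxymethoxy)phenyl]ethan-1-one | CC(=O)c1c(OCOC)cc(OCOC)c(CC=C)c1O
F8 | step 4 | (E)-1-[3-allyl-2-hydroxy-4,6-bis(methoxymethoxy)phenyl]-3-(dimethylamino)prop-2-en-1-one | CN(C)/C=C/C(=O)c1c(OCOC)cc(OCOC)c(CC=C)c1O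
F9 | step 4 | 8-allyl-3-iodo-5,7-bis(methoxymethoxy)-4H-chromen-4-one | C=CCc1c(OCOC)cc(OCOC)c2c(=O)c(I)coc12
F10 | step 6 | {4-hydroxy-3-[(Z)-3-hydroxy-3-methylbut-1-en-1-yl]phenyl}boronic acid | CC(C)(O)/C=C\c1cc(B(O)O)ccc1O
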